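A direct plan would take 1-(2,6-dihydroxy-4-methoxyphenyl)ethan-1-one A1, prenylate one hydroxyl to give the mono-ether 1-{2-hydroxy-4-methoxy-6-[(3-methylbut-2-en-1-yl)oxy]phenyl}ethan-1-one A2, close the pyranone through a ketene dithioacetal to the 2-(methylsulfanyl)chromone A3, move the prenyl group from O5 to C8 by a Claisen–Cope sequence to give the 5-hydroxy-8-prenyl-2-(methylsulfanyl)chromone A4, and finally exchange the methylsulfanyl group for the aryloxy group of benzene-1,4-diol A5. Its weakest steps would be:
- the prenyl migration, because the group would have to pass C6 and could stop there, shift [1,3] or be lost;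
- the sulfur-for-aryloxy exchange at C2, because thiolate is the poorer leaving group and prior oxidation to a sulfone would endanger the prenyl alkene;
- the carbon disulfide/iodomethane ring closure, because a free phenol and an allylic ether would have to survive excess strong base and methylating agent.

The new plan builds ring A last, on a 2-aryloxy-4-pyranone that holds O1, C2, C3, C4 and the aryl ether. It exploits the 5-hydroxy, 6-H, 7-methoxy triad of ring A beside the prenyl-bearing C8: a ketene made from a carboxyl carbon (C5) on the side-chain carbon (C8) takes up methoxyethyne (C6, C7) by [2+2] cycloaddition, and the cyclobutenone opens and recloses onto C4a. One operation forms C5–C6, C7–C8 and C4a–C5 and fixes hydroxyl, methoxy and prenyl positions by connectivity, so no prenyl migration is needed; the aryloxy group enters with the alkyne that builds the pyranone, so no sulfur chemistry or exchange at C2 is needed.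

Key step: step 7

Remark: the target has no stereocentre. Compound 10 is racemic, and its centre and the transient centres of 15 and 17 disappear before the end. Atom labels C2–C8a refer to the chromone numbering of the target.

**Step 1**
Reactants: 1 4-{[tert-butyl(dimethyl)silyl]oxy}phenol; 2 trichloroethene
Product: 3 tert-butyl{4-[(E)-1,2-dichloroethenoxy]phenoxy}dimethylsilane
Conditions: KH (1.1 equiv), THF, 0 °C; then 2 (1.2 equiv), 0 °C to rt
Reagents that add atoms: none
Why: Base-induced loss of HCl from trichloroethene gives dichloroethyne, to which the phenoxide should add anti (the known route to aryl 1,2-dichlorovinyl ethers), so the E isomer is expected, and full deprotonation with KH should keep silyl transfer between phenols low.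

**Step 2**
Reactants: 3 tert-butyl{4-[(E)-1,2-dichloroethenoxy]phenoxy}dimethylsilane
Product: 4 tert-butyl[4-(ethynyloxy)phenoxy]dimethylsilane
Conditions: n-BuLi (2.2 equiv), Et2O, −78 to −40 °C; then H2O, −78 °C; kept cold and used at once
Reagents that add atoms: none
Why: Deprotonation and loss of LiCl give the chloroalkynyl ether, chlorine–lithium exchange gives the lithium aryloxyacetylide and protonation gives the terminal aryl ynol ether (the known conversion of dichlorovinyl ethers into alkynyl ethers).

**Step 3**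
Reactants: 5 2,2,6-trimethyl-4H-1,3-dioxin-4-one; 6 1-bromo-3-methylbut-2-ene
Product: 7 2,2-dimethyl-6-(4-methylpent-3-en-1-yl)-4H-1,3-dioxin-4-one
Conditions: LiN(i-Pr)2 (1.1 equiv), THF, −78 °C; then DMPU, 6 (1.2 equiv), −78 to −30 °C
Reagents that add atoms: none
Why: Vinylogous (γ) alkylation of the lithium dienolate of the dioxinone by SN2 attack on the primary allylic bromide, which places the future C8 between the masked β-keto acid and the prenyl group.

**Step 4**
Reactants: 7 2,2-dimethyl-6-(4-methylpent-3-en-1-yl)-4H-1,3-dioxin-4-one; 4 tert-butyl[4-(ethynyloxy)phenoxy]dimethylsilane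
Product: 9 2-(4-{[tert-butyl(dimethyl)silyl]oxy}phenoxy)-6-(4-methylpent-3-en-1-yl)-4H-pyran-4-one, via acylketene 8 (not isolated)
Conditions: 4 (1.5 equiv), toluene, 110 °C, slow addition of 7
Reagents that add atoms: none
Why: Retro-[4+2] loss of acetone gives acylketene 8, which should add to the electron-rich ynol ether as a 1-oxadiene (hetero-Diels–Alder reaction of acylketenes with heteroatom-substituted alkynes), the nucleophilic CH carbon bonding to the ketene carbon and the acyl oxygen to the aryloxy-bearing carbon, so that the aryloxy group ends at C2 of the 4-pyranone.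

**Step 5**
Reactants: 9 2-(4-{[tert-butyl(dimethyl)silyl]oxy}phenoxy)-6-(4-methylpent-3-en-1-yl)-4H-pyran-4-one
Product: 10 2-[6-(4-{[tert-butyl(dimethyl)silyl]oxy}phenoxy)-4-oxo-4H-pyran-2-yl]-5-methylhex-4-enoic acid (racemic)
Conditions: LiN(SiMe3)2 (1.1 equiv), THF, −78 °C; transfer into CO2-saturated THF, −78 °C; cold 0.5 M HCl; used crude
Reagents that add atoms: carbon dioxide O=C=O
Why: The CH2 next to the pyranone is the vinylogous α-position of the ring ketone and the only acidic sp3 site, so the hindered amide base should give the extended enolate, which is carboxylated at carbon (carboxylation of a vinylogous enolate), and the new centre is racemic and is lost in step 7.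

**Step 6**
Reactants: 11 2-chloro-1,1-dimethoxyethane
Product: 12 methoxyethyne
Conditions: NaNH2 (3.1 equiv), liquid NH3, −33 °C; cold aq. NaCl; distilled into cold toluene
Reagents that add atoms: none
Why: Twofold base-induced elimination (methanol, then HCl) gives sodium methoxyacetylide, which is protonated on quenching (the standard preparation of 1-alkoxyalkynes from chloroacetaldehyde acetals).

**Step 7**
Reactants: 10 2-[6-(4-{[tert-butyl(dimethyl)silyl]oxy}phenoxy)-4-oxo-4H-pyran-2-yl]-5-methylhex-4-enoic acid; 12 methoxyethyne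
Product: 18 2-(4-{[tert-butyl(dimethyl)silyl]oxy}phenoxy)-5-hydroxy-7-methoxy-8-(3-methylbut-2-en-1-yl)-4H-chromen-4-one, via acid chloride 13 (not isolated), via pyranonyl ketene 14 (not isolated), via cyclobutenone 15 (not isolated), via dienylketene 16 (not isolated), via cyclohexadienone 17 (not isolated)
Conditions: Me2C=C(Cl)NMe2 (1.1 equiv), CH2Cl2, 0 °C to rt; evaporate; 12 (5 equiv), Et3N (1.5 equiv, slow addition), toluene, 0 °C to rt; filter, strip excess 12; toluene, 100 °C
Reagents that add atoms: none
Why: The acid chloride 13 loses HCl to ketene 14 (a vinylketene through the pyranone C=C), and stepwise [2+2] cycloaddition with methoxyethyne, in which the nucleophilic CH carbon attacks the ketene carbonyl carbon and the methoxy-bearing carbon closes on the ketene α-carbon, gives cyclobutenone 15. At 100 °C 15 should open by conrotatory 4π cleavage to dienylketene 16, ring A then closes by a thermal disrotatory 6π-electrocyclisation that joins the ketene carbon (C5) to the pyranone CH next to the side chain (C4a), and dienone 17 tautomerises to the phenol under the pull of aromatisation and of the hydrogen bond to C4=O. The closest known reaction type is the Danheiser benzannulation of vinylketenes with alkoxyalkynes, with its aryl counterpart, the Smith–Hoehn naphthol synthesis from arylketenes and alkynes. The regiochemistry needed comes from the polarisation of the ynol ether alone: the ketene oxygen becomes 5-OH, the alkyne CH becomes C6 and the methoxy carbon becomes C7 beside the prenyl-bearing C8. Only the isomer of 16 with the ketene arm cis to the pyranone can close; the electron-poor pyranonyl group should favour this inward rotation, the other isomer can return to 15, and the side-chain carbon has one carbon neighbour in the pyranone ring only (the other is O1), so there is a single site of closure. The quaternary carbon of 15 and C4a of 17 are formed racemic and are lost, so no stereocentre has to be controlled.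

**Step 8**
Reactants: 18 2-(4-{[tert-butyl(dimethyl)silyl]oxy}phenoxy)-5-hydroxy-7-methoxy-8-(3-methylbut-2-en-1-yl)-4H-chromen-4-one
Product: 19 5-hydroxy-2-(4-hydroxyphenoxy)-7-methoxy-8-(3-methylbut-2-en-1-yl)-4H-chromen-4-one (7-O-methylepimedonin G)
Conditions: Bu4NF (1.1 equiv), AcOH (1.2 equiv), THF, 0 °C
Reagents that add atoms: none
Why: Fluoride cleaves the aryl silyl ether (desilylation), and the acetic acid buffer should keep the liberated phenoxide from attacking C2 of the aryloxychromone.

## Compound list

1 | 4-{[tert-butyl(dimethyl)silyl]oxy}phenol | CC(C)(C)[Si](C)(C)Oc1ccc(O)cc1 | starting material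
2 | trichloroethene | ClC=C(Cl)Cl | starting material
3 | tert-butyl{4-[(E)-1,2-dichloroethenoxy]phenoxy}dimethylsilane | Cl/C=C(/Cl)Oc1ccc(O[Si](C)(C)C(C)(C)C)cc1 | intermediate
4 | tert-butyl[4-(ethynyloxy)phenoxy]dimethylsilane | C#COc1ccc(O[Si](C)(C)C(C)(C)C)cc1 | intermediate
5 | 2,2,6-trimethyl-4H-1,3-dioxin-4-one | CC1=CC(=O)OC(C)(C)O1 | starting material
6 | 1-bromo-3-methylbut-2-ene | CC(C)=CCBr | starting material
7 | 2,2-dimethyl-6-(4-methylpent-3-en-1-yl)-4H-1,3-dioxin-4-one | CC(C)=CCCC1=CC(=O)OC(C)(C)O1 | intermediate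
8 | 7-methylocta-1,6-diene-1,3-dione (acylketene, not isolated) | CC(C)=CCCC(=O)C=C=O | intermediate
9 | 2-(4-{[tert-butyl(dimethyl)silyl]oxy}phenoxy)-6-(4-methylpent-3-en-1-yl)-4H-pyran-4-one | CC(C)=CCCc1cc(=O)cc(Oc2ccc(O[Si](C)(C)C(C)(C)C)cc2)o1 | intermediate
10 | 2-[6-(4-{[tert-butyl(dimethyl)silyl]oxy}phenoxy)-4-oxo-4H-pyran-2-yl]-5-methylhex-4-enoic acid (racemic) | CC(C)=CCC(C(=O)O)c1cc(=O)cc(Oc2ccc(O[Si](C)(C)C(C)(C)C)cc2)o1 | intermediate
11 | 2-chloro-1,1-dimethoxyethane | COC(CCl)OC | starting material
12 | methoxyethyne | C#COC | intermediate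
13 | 2-[6-(4-{[tert-butyl(dimethyl)silyl]oxy}phenoxy)-4-oxo-4H-pyran-2-yl]-5-methylhex-4-enoyl chloride (not isolated) | CC(C)=CCC(C(=O)Cl)c1cc(=O)cc(Oc2ccc(O[Si](C)(C)C(C)(C)C)cc2)o1 | intermediate
14 | 2-[6-(4-{[tert-butyl(dimethyl)silyl]oxy}phenoxy)-4-oxo-4H-pyran-2-yl]-5-methylhexa-1,4-dien-1-one (ketene, not isolated) | CC(C)=CCC(=C=O)c1cc(=O)cc(Oc2ccc(O[Si](C)(C)C(C)(C)C)cc2)o1 | intermediate
15 | 4-[6-(4-{[tert-butyl(dimethyl)silyl]oxy}phenoxy)-4-oxo-4H-pyran-2-yl]-3-methoxy-4-(3-methylbut-2-en-1-yl)cyclobut-2-en-1-one (racemic, not isolated) | COC1=CC(=O)C1(CC=C(C)C)c1cc(=O)cc(Oc2ccc(O[Si](C)(C)C(C)(C)C)cc2)o1 | intermediate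
16 | (3E)-4-[6-(4-{[tert-butyl(dimethyl)silyl]oxy}phenoxy)-4-oxo-4H-pyran-2-yl]-3-methoxy-7-methylocta-1,3,6-trien-1-one (dienylketene, not isolated) | O=C=C/C(OC)=C(/CC=C(C)C)c1cc(=O)cc(Oc2ccc(O[Si](C)(C)C(C)(C)C)cc2)o1 | intermediate
17 | 2-(4-{[tert-butyl(dimethyl)silyl]oxy}phenoxy)-7-methoxy-8-(3-methylbut-2-en-1-yl)-4aH-chromene-4,5-dione (racemic at C4a, not isolated) | COC1=CC(=O)C2C(=O)C=C(Oc3ccc(O[Si](C)(C)C(C)(C)C)cc3)OC2=C1CC=C(C)C | intermediate
18 | 2-(4-{[tert-butyl(dimethyl)silyl]oxy}phenoxy)-5-hydroxy-7-methoxy-8-(3-methylbut-2-en-1-yl)-4H-chromen-4-one | COc1cc(O)c2c(=O)cc(Oc3ccc(O[Si](C)(C)C(C)(C)C)cc3)oc2c1CC=C(C)C | intermediate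
19 | 5-hydroxy-2-(4-hydroxyphenoxy)-7-methoxy-8-(3-methylbut-2-en-1-yl)-4H-chromen-4-one (7-O-methylepimedonin G) | COc1cc(O)c2c(=O)cc(Oc3ccc(O)cc3)oc2c1CC=C(C)C | target

Total step count: 8. Longest linear sequence: 6 (steps 1, 2, 4, 5, 7, 8).

## Steps most likely to fail

**Step 7.** The ketene may dimerise before the volatile alkyne captures it. Ring-opening of 15 may also turn the prenyl CH2 inward, where a 1,5-hydrogen shift would divert the dienylketene. The fallback would set out from 10 and close ring A by a Claisen condensation instead. Activation of 10 with 1,1'-carbonyldiimidazole and decarboxylative Claisen condensation with Mg(O2CCH2CO2Me)2 would give methyl 4-[6-(4-{[tert-butyl(dimethyl)silyl]oxy}phenoxy)-4-oxo-4H-pyran-2-yl]-7-methyl-3-oxooct-6-enoate F1. Excess NaH in THF (or DBU in toluene) would then let the pyranone dienolate carbon C4a attack the ester and give 2-(4-{[tert-butyl(dimethyl)silyl]oxy}phenoxy)-5,7-dihydroxy-8-(3-methylbut-2-en-1-yl)-4H-chromen-4-one F2. Mitsunobu methylation of the non-chelated 7-hydroxyl (MeOH, PPh3, diisopropyl azodicarboxylate) would come back to the route at 18.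

**Step 4.** Thermal polymerisation of the aryl ynol ether or dimerisation of the acylketene may outrun the cycloaddition. The fallback would set out from 7 and 4 and build the pyranone stepwise. Heating 7 with N-methoxymethanamine in toluene would trap the acylketene as N-methoxy-N,7-dimethyl-3-oxooct-6-enamide F3. Its sodium enolate (NaH) would be treated with the lithium acetylide made from 4 and n-BuLi to give 1-(4-{[tert-butyl(dimethyl)silyl]oxy}phenoxy)-9-methyldec-8-en-1-yne-3,5-dione F4. The enol oxygen of F4 would add 6-endo to the aryloxy-bearing alkyne carbon (catalytic Et3N) and come back to the route at 9.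

**Step 5.** The side-chain anion may attack C2 of a second pyranone with loss of aryloxide, or the vinylogous β-keto acid may lose CO2 during acidic work-up. The fallback would set out from 7 and bring in the carboxyl carbon before the pyranone exists. A second deprotonation of 7 (LiN(i-Pr)2, 2 equiv) and C-acylation with prop-2-en-1-yl carbonochloridate would give prop-2-en-1-yl 2-(2,2-dimethyl-4-oxo-4H-1,3-dioxin-6-yl)-5-methylhex-4-enoate F5. Thermolysis with 4 as in step 4 would give prop-2-en-1-yl 2-[6-(4-{[tert-butyl(dimethyl)silyl]oxy}phenoxy)-4-oxo-4H-pyran-2-yl]-5-methylhex-4-enoate F6. Pd(PPh3)4 (zerovalent palladium) and morpholine would remove the allyl group under neutral conditions and come back to the route at 10.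

## Further compounds

F1 | step 7 | methyl 4-[6-(4-{[tert-butyl(dimethyl)silyl]oxy}phenoxy)-4-oxo-4H-pyran-2-yl]-7-methyl-3-oxooct-6-enoate (racemic) | COC(=O)CC(=O)C(CC=C(C)C)c1cc(=O)cc(Oc2ccc(O[Si](C)(C)C(C)(C)C)cc2)o1
F2 | step 7 | 2-(4-{[tert-butyl(dimethyl)silyl]oxy}phenoxy)-5,7-dihydroxy-8-(3-methylbut-2-en-1-yl)-4H-chromen-4-one | CC(C)=CCc1c(O)cc(O)c2c(=O)cc(Oc3ccc(O[Si](C)(C)C(C)(C)C)cc3)oc12
F3 | step 4 | N-methoxy-N,7-dimethyl-3-oxooct-6-enamide | CON(C)C(=O)CC(=O)CCC=C(C)C
F4 | step 4 | 1-(4-{[tert-butyl(dimethyl)silyl]oxy}phenoxy)-9-methyldec-8-en-1-yne-3,5-dione | CC(C)=CCCC(=O)CC(=O)C#COc1ccc(O[Si](C)(C)C(C)(C)C)cc1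
F5 | step 5 | prop-2-en-1-yl 2-(2,2-dimethyl-4-oxo-4H-1,3-dioxin-6-yl)-5-methylhex-4-enoate (racemic) | C=CCOC(=O)C(CC=C(C)C)C1=CC(=O)OC(C)(C)O1
F6 | step 5 | prop-2-en-1-yl 2-[6-(4-{[tert-butyl(dimethyl)silyl]oxy}phenoxy)-4-oxo-4H-pyran-2-yl]-5-methylhex-4-enoate (racemic) | C=CCOC(=O)C(CC=C(C)C)c1cc(=O)cc(Oc2ccc(O[Si](C)(C)C(C)(C)C)cc2)o1
A1 | direct plan | 1-(2,6-dihydroxy-4-methoxyphenyl)ethan-1-one | CC(=O)c1c(O)cc(OC)cc1O
A2 | direct plan | 1-{2-hydroxy-4-methoxy-6-[(3-methylbut-2-en-1-yl)oxy]phenyl}ethan-1-one | CC(=O)c1c(O)cc(OC)cc1OCC=C(C)C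
A3 | direct plan | 7-methoxy-5-[(3-methylbut-2-en-1-yl)oxy]-2-(methylsulfanyl)-4H-chromen-4-one | COc1cc(OCC=C(C)C)c2c(=O)cc(SC)oc2c1
A4 | direct plan | 5-hydroxy-7-methoxy-8-(3-methylbut-2-en-1-yl)-2-(methylsulfanyl)-4H-chromen-4-one | COc1cc(O)c2c(=O)cc(SC)oc2c1CC=C(C)C
A5 | direct plan | benzene-1,4-diol | Oc1ccc(O)cc1
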